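**Retrosynthetic overview**

- The target, a C3,C5 1,3-diketone drawn as its C3 enol, comes from its tris-silyl ether by one global desilylation.
- The strategy rests on the C3 carbonyl carbon. With the chain numbered C1 (on guaiacyl ring A) to C7 (carbinol carbon on 4-hydroxyphenyl ring B), C3 sits between the C1=C2 styryl unit and C4, so C2–C3 and C3–C4 are both cut and C3 is supplied by carbon monoxide.
- The three components are the E-styryl bromide of ring A, CO, and the methyl-side lithium enolate of the (S)-β-silyloxy methyl ketone that carries C4–C7 and ring B.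
- The bromide comes from ferulic acid (silylation, bromodecarboxylation). The ketone comes from 4-(tert-butyldimethylsilyloxy)benzaldehyde (Brown allylation to set C7, silylation, Wacker oxidation).
- No ring is formed at any stage; arene rings A and B are bought.

Key step: step 6

Remark on the chemistry: the enol drawn in the target (C3–OH, C3=C4, C5=O) is one tautomer of the C3,C5 β-diketone. Tautomers and enol geometries interconvert freely, so the route delivers the β-diketone and the compound list writes it in the drawn enol form. The elements to control are the E C1=C2 alkene and the (S) centre at C7.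

**Step 1**
Reactants: 1 ferulic acid
Product: 3 (E)-3-[4-(tert-butyldimethylsilyloxy)-3-methoxyphenyl]prop-2-enoic acid, via bis-silyl ferulate 2 (not isolated)
Conditions: TBSCl (2.5 equiv), imidazole (5 equiv), DMF, rt; then AcOH/THF/H2O, rt
Reagents that add atoms: tert-butyldimethylsilyl chloride, CC(C)(C)[Si](C)(C)Cl
Why: Standard silylation of the phenol and the acid is followed by selective hydrolysis of the far more labile silyl ester under mild aqueous acid, which should leave the aryl silyl ether intact.

**Step 2**
Reactants: 3 (E)-3-[4-(tert-butyldimethylsilyloxy)-3-methoxyphenyl]prop-2-enoic acid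
Product: 4 (E)-[4-(2-bromoethenyl)-2-methoxyphenoxy](tert-butyl)dimethylsilane
Conditions: NBS (1.05 equiv), LiOAc (0.2 equiv), MeCN/H2O (97:3), rt
Reagents that add atoms: N-bromosuccinimide, O=C1CCC(=O)N1Br
Why: In this catalytic Hunsdiecker-type bromodecarboxylation, bromonium formation at the electron-rich styrene and carboxylate-assisted loss of CO2 should give the E alkenyl bromide, the protected phenol preventing ring bromination.

**Step 3**
Reactants: 5 4-(tert-butyldimethylsilyloxy)benzaldehyde
Product: 7 (S)-1-[4-(tert-butyldimethylsilyloxy)phenyl]but-3-en-1-ol, via diisopinocampheylborinate ester 6 (not isolated)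
Conditions: (−)-Ipc2BOMe [from (+)-α-pinene], CH2=CHCH2MgBr, Et2O, 0 °C to rt; then 5, −78 °C; then HOCH2CH2NH2, rt
Reagents that add atoms: allylmagnesium bromide, C=CC[Mg]Br
Why: In this Brown asymmetric allylboration the allylborane with isopinocampheyl groups from (+)-α-pinene delivers allyl to the Si face of the aldehyde through a closed chair transition state, which sets C7 as S (aryl outranks the allyl CH2), and the non-basic ethanolamine work-up spares the aryl silyl ether.

**Step 4**
Reactants: 7 (S)-1-[4-(tert-butyldimethylsilyloxy)phenyl]but-3-en-1-ol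
Product: 8 (S)-tert-butyl{4-[1-(tert-butyldimethylsilyloxy)but-3-en-1-yl]phenoxy}dimethylsilane
Conditions: TBSCl (1.5 equiv), imidazole (3 equiv), DMF, rt
Reagents that add atoms: tert-butyldimethylsilyl chloride, CC(C)(C)[Si](C)(C)Cl
Why: Routine O-silylation of a secondary benzylic alcohol takes place at oxygen only, so the C7 configuration is untouched.

**Step 5**
Reactants: 8 (S)-tert-butyl{4-[1-(tert-butyldimethylsilyloxy)but-3-en-1-yl]phenoxy}dimethylsilane
Product: 9 (S)-4-(tert-butyldimethylsilyloxy)-4-[4-(tert-butyldimethylsilyloxy)phenyl]butan-2-one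
Conditions: PdCl2 (10 mol %), Cu(OAc)2 (20 mol %), O2 (1 atm), DMA/H2O (7:1), rt
Reagents that add atoms: water, O
Why: In this Tsuji–Wacker oxidation divalent palladium activates the terminal alkene for Markovnikov attack of water and β-hydride elimination gives the methyl ketone, while Cu(OAc)2/O2 reoxidises palladium without releasing HCl that would threaten the silyl ethers.

**Step 6**
Reactants: 4 (E)-[4-(2-bromoethenyl)-2-methoxyphenoxy](tert-butyl)dimethylsilane, 9 (S)-4-(tert-butyldimethylsilyloxy)-4-[4-(tert-butyldimethylsilyloxy)phenyl]butan-2-one, 10 carbon monoxide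
Product: 12 (S,1E)-7-(tert-butyldimethylsilyloxy)-1-[4-(tert-butyldimethylsilyloxy)-3-methoxyphenyl]-7-[4-(tert-butyldimethylsilyloxy)phenyl]hept-1-ene-3,5-dione (written as its C3 enol), via lithium enolate 11 (not isolated)
Conditions: 9 (2.2 equiv), LiN(SiMe3)2 (2.1 equiv), THF, −78 °C; cannulate into 4 (1.0 equiv), Pd(dba)2 (5 mol %), Xantphos (6 mol %), CO (2 bar), THF, −78 °C to 25 °C (40 °C only if 4 persists); aq. NH4Cl; returned 9 recovered
Reagents that add atoms: carbon monoxide (compound 10), [C-]#[O+]
Why: Zerovalent palladium formed from Pd(dba)2 and Xantphos inserts into the C–Br bond of 4 with retention of the E geometry, CO inserts to give the cinnamoyl–palladium bromide, and enolate 11 displaces bromide and reductively eliminates through carbon, so the CO carbon becomes C3 bonded to C2 and C4. The closest known reaction type is the palladium-catalysed carbonylative α-arylation of ketones to 1,3-diketones, applied here to an alkenyl bromide, a class for which capture of acylpalladium species by enolates is also known. No ring closes and no stereocentre is made; C7 is not acidic and is carried through, and the C1=C2 geometry is that of 4. The regiochemistry of enolisation is secured by kinetic deprotonation of the methyl group (C4) with LiN(SiMe3)2 at −78 °C, because enolisation toward C6 would expel the C7 silyloxy group, and the slight excess of ketone leaves no free amide to intercept the acylpalladium. CO pressure and the wide bite angle of Xantphos should make CO insertion faster than direct alkenylation of the enolate. The acidic β-diketone product is deprotonated at once by the second equivalent of enolate, which shields it from further acylation and returns one equivalent of 9.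

**Step 7**
Reactants: 12 tris-silyl ether of the target
Product: 13 (S,1E)-7-hydroxy-1-(4-hydroxy-3-methoxyphenyl)-7-(4-hydroxyphenyl)hept-1-ene-3,5-dione (the target, drawn as its C3 enol)
Conditions: HF·pyridine, excess pyridine, THF, 0 °C to rt
Reagents that add atoms: none
Why: Fluoride cleaves the two aryl silyl ethers quickly and the secondary benzylic one more slowly, and the pyridine buffer avoids both the basic conditions that would invite retro-aldol or β-elimination and the strong acid that would ionise the C7–O bond.

**Compound list**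

1 | ferulic acid, (E)-3-(4-hydroxy-3-methoxyphenyl)prop-2-enoic acid | COc1cc(/C=C/C(=O)O)ccc1O | starting material
2 | tert-butyldimethylsilyl (E)-3-[4-(tert-butyldimethylsilyloxy)-3-methoxyphenyl]prop-2-enoate | COc1cc(/C=C/C(=O)O[Si](C)(C)C(C)(C)C)ccc1O[Si](C)(C)C(C)(C)C | intermediate
3 | (E)-3-[4-(tert-butyldimethylsilyloxy)-3-methoxyphenyl]prop-2-enoic acid | COc1cc(/C=C/C(=O)O)ccc1O[Si](C)(C)C(C)(C)C | intermediate
4 | (E)-[4-(2-bromoethenyl)-2-methoxyphenoxy](tert-butyl)dimethylsilane | COc1cc(/C=C/Br)ccc1O[Si](C)(C)C(C)(C)C | intermediate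
5 | 4-(tert-butyldimethylsilyloxy)benzaldehyde | O=Cc1ccc(O[Si](C)(C)C(C)(C)C)cc1 | starting material
6 | (S)-1-[4-(tert-butyldimethylsilyloxy)phenyl]but-3-en-1-yl diisopinocampheylborinate (isopinocampheyl groups from (+)-α-pinene) | C=CC[C@H](OB([C@@H]1C[C@@H]2C[C@@H](C2(C)C)[C@H]1C)[C@@H]1C[C@@H]2C[C@@H](C2(C)C)[C@H]1C)c1ccc(O[Si](C)(C)C(C)(C)C)cc1 | intermediate
7 | (S)-1-[4-(tert-butyldimethylsilyloxy)phenyl]but-3-en-1-ol | C=CC[C@H](O)c1ccc(O[Si](C)(C)C(C)(C)C)cc1 | intermediate
8 | (S)-tert-butyl{4-[1-(tert-butyldimethylsilyloxy)but-3-en-1-yl]phenoxy}dimethylsilane | C=CC[C@H](O[Si](C)(C)C(C)(C)C)c1ccc(O[Si](C)(C)C(C)(C)C)cc1 | intermediate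
9 | (S)-4-(tert-butyldimethylsilyloxy)-4-[4-(tert-butyldimethylsilyloxy)phenyl]butan-2-one | CC(=O)C[C@H](O[Si](C)(C)C(C)(C)C)c1ccc(O[Si](C)(C)C(C)(C)C)cc1 | intermediate
10 | carbon monoxide | [C-]#[O+] | starting material
11 | lithium (S)-4-(tert-butyldimethylsilyloxy)-4-[4-(tert-butyldimethylsilyloxy)phenyl]but-1-en-2-olate | [Li]OC(=C)C[C@H](O[Si](C)(C)C(C)(C)C)c1ccc(O[Si](C)(C)C(C)(C)C)cc1 | intermediate
12 | (S,1E)-7-(tert-butyldimethylsilyloxy)-1-[4-(tert-butyldimethylsilyloxy)-3-methoxyphenyl]-7-[4-(tert-butyldimethylsilyloxy)phenyl]hept-1-ene-3,5-dione, C3 enol form | COc1cc(/C=C/C(O)=C\C(=O)C[C@H](O[Si](C)(C)C(C)(C)C)c2ccc(O[Si](C)(C)C(C)(C)C)cc2)ccc1O[Si](C)(C)C(C)(C)C | intermediate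
13 | (S,1E)-7-hydroxy-1-(4-hydroxy-3-methoxyphenyl)-7-(4-hydroxyphenyl)hept-1-ene-3,5-dione, C3 enol form | COc1cc(/C=C/C(O)=C\C(=O)C[C@H](O)c2ccc(O)cc2)ccc1O | target

**Step count**

Total steps: 7 (two to bromide 4, three to ketone 9, the coupling, the deprotection).
Longest linear sequence: 5 steps (5 → 7 → 8 → 9 → 12 → 13, steps 3 to 7).

**Steps most likely to fail**

1. Step 6. Proton exchange between enolate 11 and the returned ketone may move the enolate to C6 and trigger β-elimination of the C7 silyloxy group. The enolate may also be acylated at oxygen, or may couple before CO has inserted. The fallback sets out from acid 3 and ketone 9 and comes back at 12. Acid 3 is treated with 1H-benzotriazole and SOCl2 in CH2Cl2 at room temperature to give 1-{(E)-3-[4-(tert-butyldimethylsilyloxy)-3-methoxyphenyl]prop-2-enoyl}-1H-benzotriazole F1. Enolate 11 (two equivalents, from 9 and LiN(SiMe3)2 at −78 °C) is then C-acylated by F1 in THF at −78 °C to 0 °C. This Claisen-type acylation of a ketone enolate with an N-acylbenzotriazole should give 12 without palladium or CO.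

2. Step 7. Once the ring B phenol is free, the C7–O bond may ionise while the secondary benzylic silyl ether is still being cleaved. That would cause loss of water to the C6=C7 dienone or erosion of the C7 configuration through a quinone methide. The fallback sets out from 7 and comes back at 13, carrying C7–O as a far more labile triethylsilyl ether. Alcohol 7 is silylated with Et3SiCl and imidazole to (S)-tert-butyldimethyl{4-[1-(triethylsilyloxy)but-3-en-1-yl]phenoxy}silane F2. Wacker oxidation as in step 5 gives (S)-4-[4-(tert-butyldimethylsilyloxy)phenyl]-4-(triethylsilyloxy)butan-2-one F3. Its lithium enolate F4 is coupled with 4 and CO as in step 6 to give the mixed silyl ether of the diketone F5. Et3N·3HF in MeCN/THF at 0 °C then removes the triethylsilyl group and both aryl silyl groups within a short exposure to give 13.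

3. Step 5. Palladium hydride migration of the terminal double bond, or anti-Markovnikov attack of water leading to the aldehyde, may compete with methyl ketone formation. The fallback sets out from 8 and comes back at 9. Oxidative cleavage with OsO4 (catalytic), NaIO4 and 2,6-lutidine in dioxane/H2O gives (S)-3-(tert-butyldimethylsilyloxy)-3-[4-(tert-butyldimethylsilyloxy)phenyl]propanal F6. Addition of CH3MgBr in THF at −78 °C gives (4S)-4-(tert-butyldimethylsilyloxy)-4-[4-(tert-butyldimethylsilyloxy)phenyl]butan-2-ol F7 as a mixture of epimers at the new carbinol, which does not matter. Oxidation with Dess–Martin periodinane and NaHCO3 in CH2Cl2 gives 9.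

**Further compounds**

F1 | step 6 | 1-{(E)-3-[4-(tert-butyldimethylsilyloxy)-3-methoxyphenyl]prop-2-enoyl}-1H-benzotriazole | COc1cc(/C=C/C(=O)n2nnc3ccccc32)ccc1O[Si](C)(C)C(C)(C)C
F2 | step 7 | (S)-tert-butyldimethyl{4-[1-(triethylsilyloxy)but-3-en-1-yl]phenoxy}silane | C=CC[C@H](O[Si](CC)(CC)CC)c1ccc(O[Si](C)(C)C(C)(C)C)cc1
F3 | step 7 | (S)-4-[4-(tert-butyldimethylsilyloxy)phenyl]-4-(triethylsilyloxy)butan-2-one | CC(=O)C[C@H](O[Si](CC)(CC)CC)c1ccc(O[Si](C)(C)C(C)(C)C)cc1
F4 | step 7 | lithium (S)-4-[4-(tert-butyldimethylsilyloxy)phenyl]-4-(triethylsilyloxy)but-1-en-2-olate | [Li]OC(=C)C[C@H](O[Si](CC)(CC)CC)c1ccc(O[Si](C)(C)C(C)(C)C)cc1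
F5 | step 7 | (S,1E)-1-[4-(tert-butyldimethylsilyloxy)-3-methoxyphenyl]-7-[4-(tert-butyldimethylsilyloxy)phenyl]-7-(triethylsilyloxy)hept-1-ene-3,5-dione, C3 enol form | COc1cc(/C=C/C(O)=C\C(=O)C[C@H](O[Si](CC)(CC)CC)c2ccc(O[Si](C)(C)C(C)(C)C)cc2)ccc1O[Si](C)(C)C(C)(C)C
F6 | step 5 | (S)-3-(tert-butyldimethylsilyloxy)-3-[4-(tert-butyldimethylsilyloxy)phenyl]propanal | O=CC[C@H](O[Si](C)(C)C(C)(C)C)c1ccc(O[Si](C)(C)C(C)(C)C)cc1
F7 | step 5 | (4S)-4-(tert-butyldimethylsilyloxy)-4-[4-(tert-butyldimethylsilyloxy)phenyl]butan-2-ol, both C2 epimers | CC(O)C[C@H](O[Si](C)(C)C(C)(C)C)c1ccc(O[Si](C)(C)C(C)(C)C)cc1
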